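Ring C of the flavone is cut at three bonds, C8a–O1, C4a–C4 and O1–C2: ring A becomes an aryne, while C2, C3, C4 and ring B come from an arylpropiolic acid. One fluoride-triggered operation inserts the aryne into the carboxyl C–O bond and lets the freed phenoxide close the pyranone by conjugate addition. The route exploits the ortho relationship in ring A between C8a (bearing O1) and C4a (bearing carbonyl carbon C4), the two positions an aryne offers; the O5 substituent alone flanks the aryne because C8 is carried as C–H and oxygenated afterwards, para to the chelated 5-hydroxyl. The aryne precursor is a dibenzyl-protected 3,5-dioxy-4-methoxy-2-silylaryl triflate.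

Key step: step 9

**Route**

Step 1
Reactants: 1 methyl 3,5-dihydroxy-4-methoxybenzoate
Product: 2 methyl 3,5-bis(benzyloxy)-4-methoxybenzoate
Conditions: BnBr, K2CO3, DMF, 60 °C
Reagents that add atoms: benzyl bromide, BrCc1ccccc1
Why: Williamson ether synthesis on the two equivalent phenols should give the symmetric dibenzyl ether, the ester being inert to K2CO3.

Step 2
Reactants: 2 methyl 3,5-bis(benzyloxy)-4-methoxybenzoate
Product: 3 [3,5-bis(benzyloxy)-4-methoxyphenyl]methanol
Conditions: LiAlH4, THF, 0 °C to rt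
Reagents that add atoms: none
Why: Hydride reduction of the ester to the primary alcohol, with aryl benzyl and methyl ethers untouched.

Step 3
Reactants: 3 [3,5-bis(benzyloxy)-4-methoxyphenyl]methanol
Product: 4 3,5-bis(benzyloxy)-4-methoxybenzaldehyde
Conditions: MnO2, CH2Cl2, rt
Reagents that add atoms: none
Why: MnO2 oxidation of a benzylic alcohol should stop cleanly at the aldehyde.

Step 4
Reactants: 4 3,5-bis(benzyloxy)-4-methoxybenzaldehyde
Product: 6 3,5-bis(benzyloxy)-4-methoxyphenol, via aryl formate 5 (not isolated)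
Conditions: mCPBA, CH2Cl2, 0 °C to rt; aq. NaHCO3 wash; then K2CO3 (cat.), MeOH, rt
Reagents that add atoms: 3-chloroperbenzoic acid, O=C(OO)c1cccc(Cl)c1
Why: Baeyer–Villiger (Dakin-type) oxidation, in which the electron-rich aryl group with its para methoxy migrates in preference to hydrogen, followed by methanolysis of the formate.

Step 5
Reactants: 6 3,5-bis(benzyloxy)-4-methoxyphenol
Product: 7 3,5-bis(benzyloxy)-2-bromo-4-methoxyphenol
Conditions: NBS (1.0 equiv), CH2Cl2, −78 °C to 0 °C
Reagents that add atoms: N-bromosuccinimide, O=C1CCC(=O)N1Br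
Why: Electrophilic aromatic bromination ortho to the free hydroxyl; the two open positions are equivalent by symmetry, so one equivalent should give a single monobromide.

Step 6
Reactants: 7 3,5-bis(benzyloxy)-2-bromo-4-methoxyphenol
Product: 10 3,5-bis(benzyloxy)-4-methoxy-2-(trimethylsilyl)phenyl trifluoromethanesulfonate, via aryl trimethylsilyl ether 8 (not isolated), via lithium silylphenoxide 9 (not isolated)
Conditions: HMDS, THF, reflux, then evaporate; n-BuLi, THF, −100 °C to −80 °C; Tf2O, −100 °C to rt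
Reagents that add atoms: hexamethyldisilazane, C[Si](C)(C)N[Si](C)(C)C; trifluoromethanesulfonic anhydride, O=S(=O)(OS(=O)(=O)C(F)(F)F)C(F)(F)F
Why: O-silylation, bromine–lithium exchange and anionic 1,3 O-to-C silyl shift (retro-Brook rearrangement), then O-triflation of the lithium phenoxide, the standard telescoped entry to ortho-silylaryl triflates, with exchange far faster than benzylic deprotonation at this temperature.

Step 7
Reactants: 11 3-(benzyloxy)-4-methoxybenzaldehyde
Product: 12 2-(benzyloxy)-4-(2,2-dibromoethenyl)-1-methoxybenzene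
Conditions: CBr4, PPh3, CH2Cl2, 0 °C
Reagents that add atoms: carbon tetrabromide, BrC(Br)(Br)Br
Why: Corey–Fuchs dibromo-olefination, a Wittig-type reaction of the aldehyde with the ylide formed from PPh3 and CBr4.

Step 8
Reactants: 12 2-(benzyloxy)-4-(2,2-dibromoethenyl)-1-methoxybenzene
Product: 14 3-[3-(benzyloxy)-4-methoxyphenyl]prop-2-ynoic acid, via lithium acetylide 13 (not isolated)
Conditions: n-BuLi (2.2 equiv), THF, −78 °C; CO2 (g), −78 °C to rt; then aq. HCl
Reagents that add atoms: carbon dioxide, O=C=O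
Why: Second half of the Corey–Fuchs sequence (exchange, Fritsch–Buttenberg–Wiechell rearrangement and deprotonation to the lithium acetylide), followed by carboxylation of the acetylide.

Step 9
Reactants: 10 3,5-bis(benzyloxy)-4-methoxy-2-(trimethylsilyl)phenyl trifluoromethanesulfonate (1.3 equiv); 14 3-[3-(benzyloxy)-4-methoxyphenyl]prop-2-ynoic acid
Product: 17 5,7-bis(benzyloxy)-2-[3-(benzyloxy)-4-methoxyphenyl]-6-methoxy-4H-chromen-4-one, via aryne 15 (not isolated), via cesium ynone phenoxide 16 (not isolated)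
Conditions: CsF (4 equiv), THF, 125 °C, sealed tube
Reagents that add atoms: none
Why: Fluoride strips the silyl group from 10 and triflate departs to give aryne 15; the cesium salt of 14 attacks it through oxygen, and the aryl anion so formed adds to the adjacent ester C=O to give a strained benzoxetene alkoxide whose collapse with C–O cleavage releases the 2-acylphenoxide 16, so that the aryne ends up inserted into the carboxyl C–O bond (C8a–O1 and C4a–C4 made). The phenoxide oxygen of 16 then attacks the alkyne terminus C2 in a 6-endo-dig oxa-Michael addition that closes ring C (O1–C2), and protonation at C3 by CsHF2 should deliver 17. The closest known reaction type is the fluoride-promoted C–O insertion of arynes into carboxylic acids, which with 3-arylpropiolic acids is known to run on to flavones. No stereocentre is created. The first selectivity needed is regioselective aryne capture: the lone alkoxy neighbour of the aryne (the C5 benzyloxy group, C8 being C–H) polarises the strained bond, so the carboxylate attacks the far carbon and the negative charge develops on the carbon next to oxygen. The second is 6-endo over 5-exo closure, favoured in the hot aprotic medium where the 4-pyranone is the more stable product and proton donors that would intercept the aryl anion are scarce.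

Step 10
Reactants: 17 5,7-bis(benzyloxy)-2-[3-(benzyloxy)-4-methoxyphenyl]-6-methoxy-4H-chromen-4-one
Product: 18 7-(benzyloxy)-2-[3-(benzyloxy)-4-methoxyphenyl]-5-hydroxy-6-methoxy-4H-chromen-4-one
Conditions: MgBr2·OEt2 (3 equiv), toluene, 80 °C; then aq. HCl
Reagents that add atoms: none
Why: Chelation-assisted Lewis acid ether cleavage, in which magnesium held between the C4 carbonyl and O5 activates only the peri benzyl ether toward bromide attack at its benzylic carbon, the other ethers having no carbonyl neighbour.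

Step 11
Reactants: 18 7-(benzyloxy)-2-[3-(benzyloxy)-4-methoxyphenyl]-5-hydroxy-6-methoxy-4H-chromen-4-one
Product: 20 7-(benzyloxy)-2-[3-(benzyloxy)-4-methoxyphenyl]-5,8-dihydroxy-6-methoxy-4H-chromen-4-one, via potassium aryl sulfate 19 (not isolated)
Conditions: K2S2O8, aq. KOH, pyridine, 10–20 °C; then HCl, Na2SO3, 90 °C
Reagents that add atoms: K2S2O8 (dipotassium peroxodisulfate), [K+].[K+].[O-]S(=O)(=O)OOS(=O)(=O)[O-]
Why: Elbs persulfate oxidation, in which the only free phenoxide (O5) attacks the peroxide oxygen through its para carbon C8 (the ortho carbon C6 is blocked by methoxy) and the aryl sulfate is then hydrolysed by acid to the quinol.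

Step 12
Reactants: 20 7-(benzyloxy)-2-[3-(benzyloxy)-4-methoxyphenyl]-5,8-dihydroxy-6-methoxy-4H-chromen-4-one
Product: 21 7-(benzyloxy)-2-[3-(benzyloxy)-4-methoxyphenyl]-5-hydroxy-6,8-dimethoxy-4H-chromen-4-one
Conditions: MeI (1.1 equiv), K2CO3, acetone, 40 °C, argon
Reagents that add atoms: iodomethane, CI
Why: Williamson methylation that should take the 8-hydroxyl only, because the 5-hydroxyl is hydrogen-bonded to the C4 carbonyl and is far less nucleophilic; exclusion of air protects the quinol.

Step 13
Reactants: 21 7-(benzyloxy)-2-[3-(benzyloxy)-4-methoxyphenyl]-5-hydroxy-6,8-dimethoxy-4H-chromen-4-one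
Product: 22 acerosin, 5,7-dihydroxy-2-(3-hydroxy-4-methoxyphenyl)-6,8-dimethoxy-4H-chromen-4-one
Conditions: H2 (1 atm), 10% Pd/C, EtOAc–MeOH, rt
Reagents that add atoms: none
Why: Catalytic hydrogenolysis of the two aryl benzyl ethers, under which methyl ethers and the C2–C3 double bond of the 4-pyranone should persist.

**Compound list**

1 | methyl 3,5-dihydroxy-4-methoxybenzoate | COC(=O)c1cc(O)c(OC)c(O)c1 | starting material
2 | methyl 3,5-bis(benzyloxy)-4-methoxybenzoate | COC(=O)c1cc(OCc2ccccc2)c(OC)c(OCc2ccccc2)c1 | intermediate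
3 | [3,5-bis(benzyloxy)-4-methoxyphenyl]methanol | OCc1cc(OCc2ccccc2)c(OC)c(OCc2ccccc2)c1 | intermediate
4 | 3,5-bis(benzyloxy)-4-methoxybenzaldehyde | O=Cc1cc(OCc2ccccc2)c(OC)c(OCc2ccccc2)c1 | intermediate
5 | 3,5-bis(benzyloxy)-4-methoxyphenyl formate (not isolated) | O=COc1cc(OCc2ccccc2)c(OC)c(OCc2ccccc2)c1 | intermediate
6 | 3,5-bis(benzyloxy)-4-methoxyphenol | Oc1cc(OCc2ccccc2)c(OC)c(OCc2ccccc2)c1 | intermediate
7 | 3,5-bis(benzyloxy)-2-bromo-4-methoxyphenol | Oc1cc(OCc2ccccc2)c(OC)c(OCc2ccccc2)c1Br | intermediate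
8 | [3,5-bis(benzyloxy)-2-bromo-4-methoxyphenoxy](trimethyl)silane (not isolated) | C[Si](C)(C)Oc1cc(OCc2ccccc2)c(OC)c(OCc2ccccc2)c1Br | intermediate
9 | lithium 3,5-bis(benzyloxy)-4-methoxy-2-(trimethylsilyl)phenolate (not isolated) | [Li+].[O-]c1cc(OCc2ccccc2)c(OC)c(OCc2ccccc2)c1[Si](C)(C)C | intermediate
10 | 3,5-bis(benzyloxy)-4-methoxy-2-(trimethylsilyl)phenyl trifluoromethanesulfonate | COc1c(OCc2ccccc2)cc(OS(=O)(=O)C(F)(F)F)c([Si](C)(C)C)c1OCc1ccccc1 | intermediate
11 | 3-(benzyloxy)-4-methoxybenzaldehyde | COc1ccc(C=O)cc1OCc1ccccc1 | starting material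
12 | 2-(benzyloxy)-4-(2,2-dibromoethenyl)-1-methoxybenzene | COc1ccc(C=C(Br)Br)cc1OCc1ccccc1 | intermediate
13 | lithium 2-[3-(benzyloxy)-4-methoxyphenyl]ethyn-1-ide (not isolated) | [Li+].[C-]#Cc1ccc(OC)c(OCc2ccccc2)c1 | intermediate
14 | 3-[3-(benzyloxy)-4-methoxyphenyl]prop-2-ynoic acid | OC(=O)C#Cc1ccc(OC)c(OCc2ccccc2)c1 | intermediate
15 | 3,5-bis(benzyloxy)-4-methoxybenzyne (not isolated) | COC1=C(OCc2ccccc2)C#CC=C1OCc1ccccc1 | intermediate
16 | cesium 3,5-bis(benzyloxy)-2-{3-[3-(benzyloxy)-4-methoxyphenyl]prop-2-ynoyl}-4-methoxyphenolate (not isolated) | [Cs+].COc1ccc(C#CC(=O)c2c([O-])cc(OCc3ccccc3)c(OC)c2OCc2ccccc2)cc1OCc1ccccc1 | intermediate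
17 | 5,7-bis(benzyloxy)-2-[3-(benzyloxy)-4-methoxyphenyl]-6-methoxy-4H-chromen-4-one | COc1ccc(-c2cc(=O)c3c(OCc4ccccc4)c(OC)c(OCc4ccccc4)cc3o2)cc1OCc1ccccc1 | intermediate
18 | 7-(benzyloxy)-2-[3-(benzyloxy)-4-methoxyphenyl]-5-hydroxy-6-methoxy-4H-chromen-4-one | COc1ccc(-c2cc(=O)c3c(O)c(OC)c(OCc4ccccc4)cc3o2)cc1OCc1ccccc1 | intermediate
19 | potassium 7-(benzyloxy)-2-[3-(benzyloxy)-4-methoxyphenyl]-5-hydroxy-6-methoxy-4-oxo-4H-chromen-8-yl sulfate (not isolated) | [K+].COc1ccc(-c2cc(=O)c3c(O)c(OC)c(OCc4ccccc4)c(OS(=O)(=O)[O-])c3o2)cc1OCc1ccccc1 | intermediate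
20 | 7-(benzyloxy)-2-[3-(benzyloxy)-4-methoxyphenyl]-5,8-dihydroxy-6-methoxy-4H-chromen-4-one | COc1ccc(-c2cc(=O)c3c(O)c(OC)c(OCc4ccccc4)c(O)c3o2)cc1OCc1ccccc1 | intermediate
21 | 7-(benzyloxy)-2-[3-(benzyloxy)-4-methoxyphenyl]-5-hydroxy-6,8-dimethoxy-4H-chromen-4-one | COc1ccc(-c2cc(=O)c3c(O)c(OC)c(OCc4ccccc4)c(OC)c3o2)cc1OCc1ccccc1 | intermediate
22 | acerosin, 5,7-dihydroxy-2-(3-hydroxy-4-methoxyphenyl)-6,8-dimethoxy-4H-chromen-4-one | COc1ccc(-c2cc(=O)c3c(O)c(OC)c(O)c(OC)c3o2)cc1O | target

**Count and risks**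

Total step count: 13. Longest linear sequence: 11 steps (steps 1–6, then 9–13, from 1 to 22); the acid branch (steps 7–8) joins at step 9.

Steps most likely to fail:

1. Step 9. The aryl anion may be protonated before it reaches the carbonyl (leaving a simple aryl ester), the propiolate may lose CO2 at 125 °C, or the phenoxide may close 5-exo instead of 6-endo. The fallback is the classical chalcone route, which sets out from 7 and 11 and returns at 17. Treatment of 7 with n-BuLi (2.2 equiv, THF, −78 °C) should deprotonate the phenol and exchange bromine to give lithium 3,5-bis(benzyloxy)-2-lithio-4-methoxyphenoxide F1 (not isolated). Acylation with N-methoxy-N-methylacetamide and acidic work-up should give 1-[2,4-bis(benzyloxy)-6-hydroxy-3-methoxyphenyl]ethan-1-one F2. Claisen–Schmidt condensation of F2 with 11 (KOH, EtOH, rt) should give (E)-1-[2,4-bis(benzyloxy)-6-hydroxy-3-methoxyphenyl]-3-[3-(benzyloxy)-4-methoxyphenyl]prop-2-en-1-one F3. Oxidative cyclisation of this 2'-hydroxychalcone (I2 cat., DMSO, 120 °C) should then give 17.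

2. Step 11. Conversion may stall because the lipophilic phenoxide dissolves poorly in the aqueous alkaline medium, and the quinol may be over-oxidised to the quinone during sulfate hydrolysis. The fallback sets out from 18 and returns at 21, bypassing 20 and step 12. Bromination para to the 5-hydroxyl (NBS, DMF, 0 °C) should give 7-(benzyloxy)-2-[3-(benzyloxy)-4-methoxyphenyl]-8-bromo-5-hydroxy-6-methoxy-4H-chromen-4-one F4. Ullmann-type methoxylation (NaOMe, CuBr, DMF–MeOH, 110 °C) should then replace bromine by methoxy and give 21.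

3. Step 10. Discrimination between the three benzyl ethers may be lost (cleavage at O7 or O3' as well), or the chelated ether may be cleaved incompletely. The fallback sets out from 17 and returns at 18. Hydrogenolysis of all three benzyl ethers (H2, Pd/C, EtOAc–MeOH) should give 5,7-dihydroxy-2-(3-hydroxy-4-methoxyphenyl)-6-methoxy-4H-chromen-4-one F5. Benzylation with two equivalents of BnBr (K2CO3, acetone, reflux) should then re-protect the 7- and 3'-hydroxyls and leave the hydrogen-bonded 5-hydroxyl free, giving 18.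

**Further compounds**

F1 | step 9 | lithium 3,5-bis(benzyloxy)-2-lithio-4-methoxyphenoxide (not isolated) | [Li]c1c(O[Li])cc(OCc2ccccc2)c(OC)c1OCc1ccccc1
F2 | step 9 | 1-[2,4-bis(benzyloxy)-6-hydroxy-3-methoxyphenyl]ethan-1-one | CC(=O)c1c(O)cc(OCc2ccccc2)c(OC)c1OCc1ccccc1
F3 | step 9 | (E)-1-[2,4-bis(benzyloxy)-6-hydroxy-3-methoxyphenyl]-3-[3-(benzyloxy)-4-methoxyphenyl]prop-2-en-1-one | COc1ccc(/C=C/C(=O)c2c(O)cc(OCc3ccccc3)c(OC)c2OCc2ccccc2)cc1OCc1ccccc1
F4 | step 11 | 7-(benzyloxy)-2-[3-(benzyloxy)-4-methoxyphenyl]-8-bromo-5-hydroxy-6-methoxy-4H-chromen-4-one | COc1ccc(-c2cc(=O)c3c(O)c(OC)c(OCc4ccccc4)c(Br)c3o2)cc1OCc1ccccc1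
F5 | step 10 | 5,7-dihydroxy-2-(3-hydroxy-4-methoxyphenyl)-6-methoxy-4H-chromen-4-one | COc1ccc(-c2cc(=O)c3c(O)c(OC)c(O)cc3o2)cc1O
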